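The decalin is completed by closing ring A onto an enantioenriched ring B through the C4–C5 bond (labdane numbering). The key step exploits two features: C4, the gem-dimethyl carbon of ring A, is a latent tertiary cation, and C5, the ring-fusion CH, lies α to the oxygen-bearing C6 of ring B, a ketone at that stage. Acid converts the prenyl-type alkene of (S)-3-methyl-3-(4-methylpent-3-enyl)cyclohexanone, whose quaternary C10 comes from a copper-catalysed asymmetric conjugate addition, into the C4 cation; the C5 enol captures it, and equilibration α to the ketone delivers the trans-decalin. The C6 ketone then directs all ring B functionalisation, and the Z side chain is added to a C9 ketone.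

Key step: step 2

Remark on numbering: bicyclic compounds carry labdane locants (ring A = C1–C5 and C10; ring B = C5–C10; gem-dimethyl on C4; angular methyl on C10; side chain C11–C16 on C9); β is the face of the C10 methyl.
Assumption: in step 1 the enantiomer of the NHC ligand is the one that delivers the (S)-ketone.

Step 1
Reactants: 1 3-methylcyclohex-2-en-1-one; 2 5-bromo-2-methylpent-2-ene
Product: 4 (S)-3-methyl-3-(4-methylpent-3-en-1-yl)cyclohexan-1-one, via homoprenylmagnesium bromide 3 (not isolated)
Conditions: 2, Mg, Et2O, 35 °C; then 1, Cu(OTf)2 (3 mol %), chiral hydroxyalkyl-imidazolinium hexafluorophosphate (NHC precursor, 4 mol %), Et2O, 0 °C; aq NH4Cl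
Reagents that add atoms: none
Why: Copper–NHC-catalysed asymmetric conjugate addition of a Grignard reagent to a β-methyl enone is an established way to all-carbon quaternary centres, and the chiral ligand selects the enone face so that C10 is set as (S).

Step 2
Reactants: 4 (S)-3-methyl-3-(4-methylpent-3-en-1-yl)cyclohexan-1-one
Product: 6 trans-fused 4,4,10-trimethyldecalin-6-one, via cis-fused C5 epimer 5 (not isolated)
Conditions: TfOH (1.5 equiv), CH2Cl2, −20 → 23 °C, stirred until the C5 epimers have equilibrated
Reagents that add atoms: none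
Why: TfOH protonates the trisubstituted alkene at C3 to give the tertiary C4 cation, the ketone enolises toward C5 under the same acid, and the C5 enol carbon captures the cation, forming the C4–C5 bond, the quaternary C4 and ring A, after which loss of the O–H proton returns the C6 ketone. The closest known reaction type is the Brønsted or Lewis acid-mediated cation–olefin cyclisation terminated by a ketone enol, an intramolecular Markovnikov hydroalkylation of an alkene by a ketone (acid-promoted Conia-ene-type α-tert-alkylation). Ring A closes in a 6-(enolexo)-endo-trig mode: both alkene carbons end up inside the new six-membered ring and the enol double bond stays outside it. C10 already carries its (S) configuration from step 1 and C4 is not stereogenic; whichever C5 epimer forms first (the cis-fused 5 is expected kinetically), the position α to the C6 carbonyl epimerises through the enol to the trans-fused ketone 6, so the ring fusion is under thermodynamic control. The step needs regioselection between the two α-carbons and chemoselection against carbonyl-ene (Prins) addition of the alkene to the protonated ketone: only the C5 enol can reach C4 through a six-membered transition state (the C7 enol would need an eight-membered ring), and the Prins adduct, a bridged tertiary alcohol, can revert under strong protic acid whereas the C-alkylation cannot.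

Step 3
Reactants: 6 trans-fused 4,4,10-trimethyldecalin-6-one
Product: 7 4,4,10-trimethyl-trans-decal-7-en-6-one
Conditions: IBX (1.5 equiv), DMSO/PhF, 70 °C
Reagents that add atoms: none
Why: IBX-mediated α,β-dehydrogenation of a ketone through its enol can only introduce the C7=C8 bond, because the carbons next to C5 (C4 and C10) are quaternary and offer no hydrogen for desaturation on that side.

Step 4
Reactants: 7 4,4,10-trimethyl-trans-decal-7-en-6-one
Product: 8 6-(trimethylsilyloxy)-4,4,8α,10-tetramethyl-trans-decal-6-ene
Conditions: Me2CuLi (from MeLi and CuI), TMSCl, THF, −78 °C; Et3N, cold aq NaHCO3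
Reagents that add atoms: lithium dimethylcuprate [Li+].C[Cu-]C; chlorotrimethylsilane C[Si](C)(C)Cl
Why: Cuprate 1,4-addition (Gilman reagent) with in situ silylation of the enolate delivers the methyl to C8 anti to the axial C10 methyl (8α), a stereocentre that is erased in step 5.

Step 5
Reactants: 8 6-(trimethylsilyloxy)-4,4,8α,10-tetramethyl-trans-decal-6-ene
Product: 9 4,4,8,10-tetramethyl-trans-decal-7-en-6-one
Conditions: Pd(OAc)2 (1.1 equiv), MeCN, 23 °C
Reagents that add atoms: none
Why: In this Saegusa–Ito oxidation the palladium enolate loses H8, its only β-hydrogen, which regenerates the C7=C8 enone now carrying the C8 methyl.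

Step 6
Reactants: 9 4,4,8,10-tetramethyl-trans-decal-7-en-6-one
Product: 10 4,4,8,10-tetramethyl-trans-decal-7-ene-6,9-dione
Conditions: Pd(OH)2/C (5 mol %), t-BuOOH (5 equiv), K2CO3 (0.25 equiv), CH2Cl2, 4 °C
Reagents that add atoms: tert-butyl hydroperoxide CC(C)(C)OO
Why: The Pd(OH)2/C–TBHP allylic oxidation of an α,β-enone at its γ-methylene to the ene-1,4-dione should act on C9H2, the only allylic methylene, in preference to the C8 methyl, as in the isophorone to ketoisophorone case.

Step 7
Reactants: 10 4,4,8,10-tetramethyl-trans-decal-7-ene-6,9-dione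
Product: 11 6β-hydroxy-4,4,8,10-tetramethyl-trans-decal-7-en-9-one
Conditions: NaBH4 (1.0 equiv), CeCl3·7H2O (1.1 equiv), MeOH, −78 °C
Reagents that add atoms: none
Why: In this Luche 1,2-reduction the C6 carbonyl (flanked by a CH and a vinylic CH) should react before the C9 carbonyl (flanked by quaternary C10 and the methyl-bearing C8), as in the C4-selective reduction of ketoisophorone, and hydride arrives on the α face because the β face is blocked by the axial methyls on C4 and C10, giving the 6β-alcohol.

Step 8
Reactants: 12 (Z)-3-methylpent-2-en-4-yn-1-ol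
Product: 13 (Z)-tert-butyldimethyl[(3-methylpent-2-en-4-yn-1-yl)oxy]silane
Conditions: TBSCl, imidazole, DMF, 23 °C
Reagents that add atoms: tert-butyldimethylsilyl chloride CC(C)(C)[Si](C)(C)Cl
Why: Standard silyl ether formation on a primary alcohol leaves the Z enyne untouched.

Step 9
Reactants: 13 (Z)-tert-butyldimethyl[(3-methylpent-2-en-4-yn-1-yl)oxy]silane
Product: 14 (Z)-tert-butyldimethyl[(3-methylpenta-2,4-dien-1-yl)oxy]silane
Conditions: H2 (1 atm), Pd/CaCO3 poisoned with Pb(OAc)2 (Lindlar catalyst), quinoline, hexane, 23 °C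
Reagents that add atoms: none
Why: Lindlar semihydrogenation stops at the alkene for the terminal alkyne and leaves the trisubstituted Z alkene and its geometry intact.

Step 10
Reactants: 14 (Z)-tert-butyldimethyl[(3-methylpenta-2,4-dien-1-yl)oxy]silane
Product: 16 (Z)-5-(tert-butyldimethylsilyloxy)-3-methylpent-3-en-1-ol, via B-alkyl-9-BBN adduct 15 (not isolated)
Conditions: 9-BBN, THF, 0 → 23 °C; then NaOH, H2O2, 0 °C
Reagents that add atoms: hydrogen peroxide OO
Why: Hydroboration–oxidation with 9-BBN places boron on the terminal carbon of the monosubstituted vinyl group (anti-Markovnikov) and ignores the trisubstituted alkene, giving the primary homoallylic alcohol.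

Step 11
Reactants: 16 (Z)-5-(tert-butyldimethylsilyloxy)-3-methylpent-3-en-1-ol
Product: 17 (Z)-tert-butyl[(5-iodo-3-methylpent-2-en-1-yl)oxy]dimethylsilane
Conditions: I2, PPh3, imidazole, CH2Cl2, 0 °C
Reagents that add atoms: iodine [I][I]
Why: Appel-type iodination converts the primary alcohol into the iodide by SN2 under neutral conditions, without allylic transposition or loss of the Z geometry.

Step 12
Reactants: 11 6β-hydroxy-4,4,8,10-tetramethyl-trans-decal-7-en-9-one; 17 (Z)-tert-butyl[(5-iodo-3-methylpent-2-en-1-yl)oxy]dimethylsilane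
Product: 19 6β,9β-dihydroxy-9α-[(Z)-5-(tert-butyldimethylsilyloxy)-3-methylpent-3-en-1-yl]-4,4,8,10-tetramethyl-trans-decal-7-ene, via alkyllithium 18 (not isolated)
Conditions: 17 (3 equiv), t-BuLi (6 equiv), Et2O, −78 °C; then 11, THF, −78 → 0 °C; aq NH4Cl
Reagents that add atoms: none
Why: Iodine–lithium exchange gives the primary alkyllithium, which after deprotonating the C6 hydroxyl adds 1,2 to the non-enolisable C9 ketone (C10 quaternary, C8 sp2) from the α face opposite the C10 methyl; the configuration created at C9 is immaterial because C9 becomes sp2 in step 13.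

Step 13
Reactants: 19 6β,9β-dihydroxy-9α-[(Z)-5-(tert-butyldimethylsilyloxy)-3-methylpent-3-en-1-yl]-4,4,8,10-tetramethyl-trans-decal-7-ene
Product: 20 (13Z)-labda-8,13-diene-6β,7α,15-triol
Conditions: 0.5 M aq HCl, THF, 0 → 23 °C
Reagents that add atoms: water O
Why: In this acid-catalysed 1,3-allylic transposition the tertiary allylic C9–OH ionises to the C7–C9 allyl cation, which water should capture at C7 on the α face (axial attack anti to the 6β-OH, possibly through a transient 6β,7β-epoxide opened at allylic C7 with inversion), giving the tetrasubstituted C8=C9 alkene and the 7α-alcohol while the TBS ether is hydrolysed.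

Step 14
Reactants: 20 (13Z)-labda-8,13-diene-6β,7α,15-triol
Product: 21 (13Z)-6β-hydroxylabda-8,13-diene-7α,15-diyl diacetate
Conditions: Ac2O (2.5 equiv), pyridine, DMAP (5 mol %), CH2Cl2, 0 °C
Reagents that add atoms: acetic anhydride CC(=O)OC(C)=O
Why: DMAP-catalysed acetylation should esterify the primary C15 and the allylic C7 hydroxyls, whereas the 6β-hydroxyl, 1,3-diaxial to the methyls on C4 and C10, is too hindered to react under these conditions.

Compound list
1 | 3-methylcyclohex-2-en-1-one | CC1=CC(=O)CCC1 | starting material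
2 | 5-bromo-2-methylpent-2-ene | CC(C)=CCCBr | starting material
3 | (4-methylpent-3-en-1-yl)magnesium bromide (homoprenylmagnesium bromide) | CC(C)=CCC[Mg]Br | intermediate
4 | (S)-3-methyl-3-(4-methylpent-3-en-1-yl)cyclohexan-1-one | C[C@@]1(CCC=C(C)C)CCCC(=O)C1 | intermediate
5 | cis-fused 4,4,10-trimethyldecalin-6-one (5β-H, 10β-CH3; C5 epimer of 6) | C1CCC(=O)[C@@H]2C(C)(C)CCC[C@]12C | intermediate
6 | trans-fused 4,4,10-trimethyldecalin-6-one (5α-H, 10β-CH3) | C1CCC(=O)[C@H]2C(C)(C)CCC[C@]12C | intermediate
7 | 4,4,10-trimethyl-trans-decal-7-en-6-one (5α-H, 10β-CH3) | C1C=CC(=O)[C@H]2C(C)(C)CCC[C@]12C | intermediate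
8 | 6-(trimethylsilyloxy)-4,4,8α,10-tetramethyl-trans-decal-6-ene (5α-H, 10β-CH3) | C1[C@H](C)C=C(O[Si](C)(C)C)[C@H]2C(C)(C)CCC[C@]12C | intermediate
9 | 4,4,8,10-tetramethyl-trans-decal-7-en-6-one (5α-H, 10β-CH3) | C1C(C)=CC(=O)[C@H]2C(C)(C)CCC[C@]12C | intermediate
10 | 4,4,8,10-tetramethyl-trans-decal-7-ene-6,9-dione (5α-H, 10β-CH3) | O=C1C(C)=CC(=O)[C@H]2C(C)(C)CCC[C@]12C | intermediate
11 | 6β-hydroxy-4,4,8,10-tetramethyl-trans-decal-7-en-9-one (5α-H, 10β-CH3) | O=C1C(C)=C[C@@H](O)[C@H]2C(C)(C)CCC[C@]12C | intermediate
12 | (Z)-3-methylpent-2-en-4-yn-1-ol | C#C/C(C)=C\CO | starting material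
13 | (Z)-tert-butyldimethyl[(3-methylpent-2-en-4-yn-1-yl)oxy]silane | C#C/C(C)=C\CO[Si](C)(C)C(C)(C)C | intermediate
14 | (Z)-tert-butyldimethyl[(3-methylpenta-2,4-dien-1-yl)oxy]silane | C=C/C(C)=C\CO[Si](C)(C)C(C)(C)C | intermediate
15 | 9-[(Z)-5-(tert-butyldimethylsilyloxy)-3-methylpent-3-en-1-yl]-9-borabicyclo[3.3.1]nonane | CC(C)(C)[Si](C)(C)OC/C=C(/C)CCB1C2CCCC1CCC2 | intermediate
16 | (Z)-5-(tert-butyldimethylsilyloxy)-3-methylpent-3-en-1-ol | OCC/C(C)=C\CO[Si](C)(C)C(C)(C)C | intermediate
17 | (Z)-tert-butyl[(5-iodo-3-methylpent-2-en-1-yl)oxy]dimethylsilane | ICC/C(C)=C\CO[Si](C)(C)C(C)(C)C | intermediate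
18 | [(Z)-5-(tert-butyldimethylsilyloxy)-3-methylpent-3-en-1-yl]lithium | [Li]CC/C(C)=C\CO[Si](C)(C)C(C)(C)C | intermediate
19 | 6β,9β-dihydroxy-9α-[(Z)-5-(tert-butyldimethylsilyloxy)-3-methylpent-3-en-1-yl]-4,4,8,10-tetramethyl-trans-decal-7-ene (5α-H, 10β-CH3) | O[C@@]1(CC/C(C)=C\CO[Si](C)(C)C(C)(C)C)C(C)=C[C@@H](O)[C@H]2C(C)(C)CCC[C@]12C | intermediate
20 | (13Z)-labda-8,13-diene-6β,7α,15-triol | OC/C=C(/C)CCC1=C(C)[C@H](O)[C@@H](O)[C@H]2C(C)(C)CCC[C@]12C | intermediate
21 | (13Z)-6β-hydroxylabda-8,13-diene-7α,15-diyl diacetate | CC(=O)OC/C=C(/C)CCC1=C(C)[C@H](OC(C)=O)[C@@H](O)[C@H]2C(C)(C)CCC[C@]12C | target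

Total step count: 14 steps.
Longest linear sequence: 10 steps (steps 1–7 and 12–14); steps 8–11 build the side chain separately.

Steps most likely to fail

Step 2 (key step). The alkene may add to the acid-activated carbonyl (Prins closure to a bridged alcohol), or the C4 cation may lose a proton or oligomerise, faster than the sparsely populated C5 enol captures it. The fallback sets out from 4 and separates cation generation from enol formation. Markovnikov hydrochlorination (HCl, CH2Cl2, −78 °C) should give the tertiary chloride (S)-3-(4-chloro-4-methylpentyl)-3-methylcyclohexan-1-one F1. Silylation under equilibrating conditions (TMSOTf, Et3N) should give the C5 silyl enol ether (S)-{[3-(4-chloro-4-methylpentyl)-3-methylcyclohex-1-en-1-yl]oxy}trimethylsilane F2 together with its C7 regioisomer (R)-{[5-(4-chloro-4-methylpentyl)-5-methylcyclohex-1-en-1-yl]oxy}trimethylsilane F3. TiCl4 (CH2Cl2, −78 → −40 °C) then ionises the tertiary chloride, and only the enol carbon C5 of F2 can capture the cation through a six-membered transition state (intramolecular Lewis acid-mediated α-tert-alkylation of a silyl enol ether). This again forms the C4–C5 bond and ring A, now with no free carbonyl and no protic acid. Brief equilibration with NaOMe in MeOH should give 6, where the route is rejoined; F3 returns F1 on work-up and is recycled.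

Step 7. Hydride may be delivered to the C9 carbonyl instead of, or as well as, the C6 carbonyl. The fallback sets out from 10 and moves the selection from the reduction to an oxidation. Exhaustive Luche reduction (excess NaBH4, CeCl3·7H2O, MeOH, 0 °C; hydride from the α face at both carbonyls) should give 4,4,8,10-tetramethyl-trans-decal-7-ene-6β,9β-diol F4. MnO2 (CH2Cl2, 23 °C) should then oxidise the quasi-equatorial allylic 9β-hydroxyl, whose axial C–H bond overlaps with the alkene π system, and leave the quasi-axial 6β-hydroxyl, which is also shielded by two syn-axial methyls, giving 11.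

Step 13. The allyl cation may lose a proton to give dienes, be captured by the side-chain alkene, or be attacked at C7 from the β face. The fallback sets out from 19 and avoids a free cation. A suprafacial 1,3-transposition with Ph3SiOReO3 (cat., Et2O, −50 °C; [3,3] shift of the perrhenate ester) should move the 9β-oxygen to C7 on the same face and give (13Z)-15-(tert-butyldimethylsilyloxy)labda-8,13-diene-6β,7β-diol F5. A Mitsunobu reaction with AcOH (PPh3, DIAD, THF) then inverts the less hindered allylic C7 carbinol to give (13Z)-15-(tert-butyldimethylsilyloxy)-6β-hydroxylabda-8,13-dien-7α-yl acetate F6. TBAF (THF, 0 °C) frees the primary alcohol to give (13Z)-6β,15-dihydroxylabda-8,13-dien-7α-yl acetate F7, and Ac2O/pyridine acetylates C15 to give 21.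

Further compounds
F1 | step 2 | (S)-3-(4-chloro-4-methylpentyl)-3-methylcyclohexan-1-one | C[C@@]1(CCCC(C)(C)Cl)CCCC(=O)C1
F2 | step 2 | (S)-{[3-(4-chloro-4-methylpentyl)-3-methylcyclohex-1-en-1-yl]oxy}trimethylsilane | C[C@@]1(CCCC(C)(C)Cl)CCCC(O[Si](C)(C)C)=C1
F3 | step 2 | (R)-{[5-(4-chloro-4-methylpentyl)-5-methylcyclohex-1-en-1-yl]oxy}trimethylsilane | C[C@@]1(CCCC(C)(C)Cl)CCC=C(O[Si](C)(C)C)C1
F4 | step 7 | 4,4,8,10-tetramethyl-trans-decal-7-ene-6β,9β-diol (5α-H, 10β-CH3) | O[C@H]1C(C)=C[C@@H](O)[C@H]2C(C)(C)CCC[C@]12C
F5 | step 13 | (13Z)-15-(tert-butyldimethylsilyloxy)labda-8,13-diene-6β,7β-diol | CC(C)(C)[Si](C)(C)OC/C=C(/C)CCC1=C(C)[C@@H](O)[C@@H](O)[C@H]2C(C)(C)CCC[C@]12C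
F6 | step 13 | (13Z)-15-(tert-butyldimethylsilyloxy)-6β-hydroxylabda-8,13-dien-7α-yl acetate | CC(C)(C)[Si](C)(C)OC/C=C(/C)CCC1=C(C)[C@H](OC(C)=O)[C@@H](O)[C@H]2C(C)(C)CCC[C@]12C
F7 | step 13 | (13Z)-6β,15-dihydroxylabda-8,13-dien-7α-yl acetate | OC/C=C(/C)CCC1=C(C)[C@H](OC(C)=O)[C@@H](O)[C@H]2C(C)(C)CCC[C@]12C
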